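Germacrane numbering is used: ring C1–C10, C14 on C10, C15 on C4, C11–C13 on C7. The fifteen skeletal carbons are one head-to-tail farnesyl chain whose ends, C6 and C7, are joined in the ring.
Retrosynthesis: the ester O–CH3 bond, the C14–O bonds and the O8–acyl bond are cut first, then the lactone O–C12 bond with the C6–O, C8–O and C12–O bonds, and last the ring bond C6–C7, which opens the macrocycle to (2E,6E)-farnesyl diphosphate and farnesol.
Forward: farnesol is diphosphorylated, (+)-germacrene A synthase closes the ten-membered ring, three cytochrome P450 enzymes oxidise C12 to the acid and hydroxylate C8 and then C6, and the γ-lactone ring closes by itself to give eupatolide.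
The 8-hydroxyl is then methacryloylated, SeO2 oxidises C14 and turns the C1–C10 olefin ring-cis, and the C14 alcohol is taken through the aldehyde and the acid to the methyl ester.
Stereochemistry: C7 (R) is set by the cyclase, C8 (R) and C6 (R) by the two hydroxylases; the E C4–C5 olefin comes from the farnesyl chain and the ring-cis C1–C10 olefin from the [2,3] shift of the SeO2 oxidation.

Key step: step 3

Assumption: the recombinant enzymes (cyclase from Escherichia coli, the three cytochrome P450 enzymes as yeast microsomes that carry a P450 reductase) are taken as catalysts available by standard expression; diphosphate 3 is handled as its triammonium salt and drawn as the free acid.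

Step 1
Reactants: 1 (2E,6E)-farnesol
Product: 2 (2E,6E)-farnesyl chloride
Conditions: NCS, Me2S, CH2Cl2, −40 °C to 0 °C
Reagents that add atoms: N-chlorosuccinimide, O=C1CCC(=O)N1Cl
Why: Corey–Kim chlorination, in which the alkoxysulfonium salt of 1 is displaced by chloride at the primary carbon (SN2), should give the allylic chloride without allylic transposition or loss of olefin geometry.

Step 2
Reactants: 2 (2E,6E)-farnesyl chloride
Product: 3 (2E,6E)-farnesyl diphosphate (triammonium salt)
Conditions: (Bu4N)3HP2O7, MeCN, rt; then cation exchange (sulfonic acid resin, NH4+ form), aq NH4HCO3/iPrOH, lyophilisation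
Reagents that add atoms: tris(tetrabutylammonium) hydrogen diphosphate, CCCC[N+](CCCC)(CCCC)CCCC.CCCC[N+](CCCC)(CCCC)CCCC.CCCC[N+](CCCC)(CCCC)CCCC.OP(=O)([O-])OP(=O)([O-])[O-]
Why: SN2 displacement of the primary allylic chloride by the diphosphate anion in a dipolar aprotic solvent, the standard chemical diphosphorylation of prenyl halides, should give the diphosphate with both E olefins intact.

Step 3
Reactants: 3 (2E,6E)-farnesyl diphosphate (triammonium salt)
Product: 4 (+)-germacrene A, (7R)-germacra-1(10)E,4E,11-triene
Conditions: recombinant (+)-germacrene A synthase (Cichorium intybus enzyme, from Escherichia coli), MgCl2, dithiothreitol, HEPES buffer pH 7.5, pentane overlay, 30 °C; pentane phase dried and concentrated below 20 °C, kept cold in solution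
Reagents that add atoms: none
Why: Mg2+-assisted ionisation of the diphosphate gives the allyl cation spread over C6, C5 and C4, the distal C7–C11 olefin of the folded chain attacks C6 through C7, and the tertiary C11 cation so formed loses a proton from one methyl group to leave the isopropenyl group. The closest known reaction type is the cation–olefin macrocyclisation catalysed by class-one sesquiterpene cyclases, and this enzyme with this substrate is the known first step of germacranolide biosynthesis. The ten-membered ring closes by a 1,10-closure of the farnesyl chain, Markovnikov and exo with respect to the attacking olefin (C11 stays outside the ring) and without allylic transposition at the cation end, so the 2E olefin of 3 becomes the E C4–C5 olefin. The one new stereocentre, C7, is fixed as R by the face of the C7–C11 olefin that the active-site fold presents to C6. The step needs 1,10-closure to win over 1,6- and 1,11-closure, over capture of the cation by water and over further cyclisation of the product; the 2E geometry of 3 forbids 1,6-closure without prior isomerisation, and the enzyme pocket, the neutral pH, the pentane overlay and the low temperature should secure the rest.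

Step 4
Reactants: 4 (+)-germacrene A
Product: 7 germacrene A acid (germacra-1(10),4,11(13)-trien-12-oic acid), via germacratrien-12-ol 5 (not isolated), via germacratrien-12-al 6 (not isolated)
Conditions: germacrene A oxidase CYP71AV8 with cytochrome P450 reductase (Saccharomyces cerevisiae microsomes), air, NADP+ (cat.), D-glucose 6-phosphate, glucose-6-phosphate dehydrogenase, Tris-HCl buffer pH 7.5, substrate added in a little DMSO, 30 °C; EtOAc extraction at pH 6
Reagents that add atoms: dioxygen, O=O
Why: germacrene A oxidase, a cytochrome P450, is known to take this hydrocarbon through three successive oxygen-rebound oxidations of the allylic C12 methyl group (alcohol, aldehyde, acid; enzymatic C–H hydroxylation) while the two ring olefins and C7 stay untouched.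

Step 5
Reactants: 7 germacrene A acid
Product: 8 8β-hydroxygermacrene A acid
Conditions: germacrene A acid 8β-hydroxylase CYP71BL1 (Helianthus annuus) with cytochrome P450 reductase (yeast microsomes), air, NADP+ (cat.), D-glucose 6-phosphate, glucose-6-phosphate dehydrogenase, Tris-HCl buffer pH 7.5, 30 °C; EtOAc extraction at pH 6
Reagents that add atoms: dioxygen, O=O
Why: cytochrome P450 C–H hydroxylation with oxygen rebound and retention, known for this enzyme and this acid, should place the hydroxyl on the β face of C8, so that the new stereocentre (R) is set by the way the enzyme holds the substrate over its haem iron.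

Step 6
Reactants: 8 8β-hydroxygermacrene A acid
Product: 10 eupatolide (8β-hydroxycostunolide), via 6α,8β-dihydroxygermacrene A acid 9 (not isolated)
Conditions: eupatolide synthase CYP71DD6 (Helianthus annuus) with cytochrome P450 reductase (yeast microsomes), air, NADP+ (cat.), D-glucose 6-phosphate, glucose-6-phosphate dehydrogenase, Tris-HCl buffer pH 7.5, 30 °C; EtOAc extraction, chromatography on neutral silica
Reagents that add atoms: dioxygen, O=O
Why: cytochrome P450 allylic C–H hydroxylation, known for this enzyme and this substrate, should place the hydroxyl on the α face of C6 (R, enzyme control), after which the 6α-hydroxy acid 9 closes at once to the trans-fused γ-lactone (spontaneous lactonisation, as in costunolide formation), whereas the 8β-hydroxyl, as the stability of 8 shows, does not close onto C12.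

Step 7
Reactants: 10 eupatolide; 11 methacrylic anhydride
Product: 12 8-O-methacryloyleupatolide (8β-methacryloyloxycostunolide)
Conditions: Et3N, 4-(dimethylamino)pyridine (cat.), CH2Cl2, 0 °C to rt
Reagents that add atoms: methacrylic anhydride (11), C=C(C)C(=O)OC(=O)C(C)=C
Why: nucleophile-catalysed acyl transfer (Steglich-type acylation) to the only free hydroxyl under weakly basic, aprotic conditions should leave the lactone in place and touch no stereocentre.

Step 8
Reactants: 12 8-O-methacryloyleupatolide
Product: 13 8β-methacryloyloxy-14-hydroxygermacra-1(10),4E,11(13)-trien-12,6α-olide with ring-cis C1–C10 olefin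
Conditions: SeO2 (cat.), tBuOOH, CH2Cl2, rt
Reagents that add atoms: tert-butyl hydroperoxide, CC(C)(C)OO (terminal oxygen source); SeO2, O=[Se]=O (oxygen carrier)
Why: Riley allylic oxidation in its catalytic SeO2/tBuOOH form, in which the ene reaction should take place at the more electron-rich C1–C10 olefin (the C4–C5 olefin is deactivated by the allylic C6 oxygen) with hydrogen loss from C14, and the [2,3] shift of the allylseleninic acid should deliver oxygen to C14 and re-form the olefin with C14 trans to C2, which is the ring-cis geometry known to result from germacranolides of the costunolide and parthenolide type.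

Step 9
Reactants: 13 the C14 allylic alcohol
Product: 14 8β-methacryloyloxy-14-oxogermacra-1(10),4E,11(13)-trien-12,6α-olide (ring-cis C1–C10)
Conditions: Dess–Martin periodinane, NaHCO3, CH2Cl2, 0 °C to rt
Reagents that add atoms: none
Why: Dess–Martin oxidation of a primary allylic alcohol under buffered, near-neutral conditions should give the enal without olefin isomerisation or acid-induced transannular cyclisation.

Step 10
Reactants: 14 the C14 aldehyde
Product: 15 8β-methacryloyloxygermacra-1(10),4E,11(13)-trien-12,6α-olid-14-oic acid (ring-cis C1–C10)
Conditions: NaClO2, NaH2PO4, 2-methyl-2-butene, tBuOH/H2O, 0 °C to rt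
Reagents that add atoms: NaClO2 (sodium chlorite), [Na+].[O-]Cl=O
Why: Pinnick oxidation should convert the conjugated aldehyde into the acid selectively, with 2-methyl-2-butene taking up the hypochlorous acid before it can reach the C4–C5 olefin and the electron-poor acrylate units staying inert.

Step 11
Reactants: 15 the C14 acid
Product: 16 methyl 8β-methacryloyloxygermacra-1(10),4E,11(13)-trien-12,6α-olid-14-oate (ring-cis C1–C10), the target
Conditions: MeI, KHCO3, DMF, rt
Reagents that add atoms: iodomethane, CI
Why: SN2 O-alkylation of the carboxylate with iodomethane under a weak base should give the methyl ester and avoids diazomethane, which would add to the α-methylene lactone by dipolar cycloaddition.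

Compound list
1 | (2E,6E)-farnesol | CC(C)=CCC/C(C)=C/CC/C(C)=C/CO | starting material
2 | (2E,6E)-farnesyl chloride | CC(C)=CCC/C(C)=C/CC/C(C)=C/CCl | intermediate
3 | (2E,6E)-farnesyl diphosphate, drawn as the free acid, handled as the triammonium salt | CC(C)=CCC/C(C)=C/CC/C(C)=C/COP(=O)(O)OP(=O)(O)O | intermediate
4 | (+)-germacrene A, (7R)-germacra-1(10)E,4E,11-triene, H-7 α | C1C/C(C)=C/CC/C(C)=C/C[C@@H]1C(C)=C | intermediate
5 | (7R)-germacra-1(10)E,4E,11(13)-trien-12-ol | C1C/C(C)=C/CC/C(C)=C/C[C@@H]1C(=C)CO | intermediate (not isolated)
6 | (7R)-germacra-1(10)E,4E,11(13)-trien-12-al | C1C/C(C)=C/CC/C(C)=C/C[C@@H]1C(=C)C=O | intermediate (not isolated)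
7 | germacrene A acid, (7R)-germacra-1(10)E,4E,11(13)-trien-12-oic acid | C1C/C(C)=C/CC/C(C)=C/C[C@@H]1C(=C)C(=O)O | intermediate
8 | 8β-hydroxygermacrene A acid, (7R,8R), H-7 α, OH-8 β | O[C@@H]1C/C(C)=C/CC/C(C)=C/C[C@@H]1C(=C)C(=O)O | intermediate
9 | 6α,8β-dihydroxygermacrene A acid, (6R,7R,8R) | O[C@@H]1C/C(C)=C/CC/C(C)=C/[C@@H](O)[C@@H]1C(=C)C(=O)O | intermediate (not isolated)
10 | eupatolide, (6R,7R,8R)-8β-hydroxygermacra-1(10)E,4E,11(13)-trien-12,6α-olide, trans-fused lactone | O[C@@H]1C/C(C)=C/CC/C(C)=C/[C@H]2OC(=O)C(=C)[C@@H]21 | intermediate
11 | methacrylic anhydride | C=C(C)C(=O)OC(=O)C(C)=C | starting material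
12 | 8-O-methacryloyleupatolide, ring-trans C1–C10 olefin (C9 trans to C2) | C=C(C)C(=O)O[C@@H]1C/C(C)=C/CC/C(C)=C/[C@H]2OC(=O)C(=C)[C@@H]21 | intermediate
13 | 8β-methacryloyloxy-14-hydroxygermacra-1(10),4E,11(13)-trien-12,6α-olide, ring-cis C1–C10 olefin (C9 cis to C2, C14 trans to C2) | C=C(C)C(=O)O[C@@H]1C/C(CO)=C\CC/C(C)=C/[C@H]2OC(=O)C(=C)[C@@H]21 | intermediate
14 | 8β-methacryloyloxy-14-oxogermacra-1(10),4E,11(13)-trien-12,6α-olide, ring-cis C1–C10 olefin | C=C(C)C(=O)O[C@@H]1C/C(C=O)=C\CC/C(C)=C/[C@H]2OC(=O)C(=C)[C@@H]21 | intermediate
15 | 8β-methacryloyloxygermacra-1(10),4E,11(13)-trien-12,6α-olid-14-oic acid, ring-cis C1–C10 olefin | C=C(C)C(=O)O[C@@H]1C/C(C(=O)O)=C\CC/C(C)=C/[C@H]2OC(=O)C(=C)[C@@H]21 | intermediate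
16 | methyl (6R,7R,8R)-8β-methacryloyloxygermacra-1(10),4E,11(13)-trien-12,6α-olid-14-oate, ring-cis C1–C10 olefin | C=C(C)C(=O)O[C@@H]1C/C(C(=O)OC)=C\CC/C(C)=C/[C@H]2OC(=O)C(=C)[C@@H]21 | target

Total step count: 11. Longest linear sequence: 11 steps (1 to 16).

Steps most likely to fail

Step 3. The cyclisation itself is well precedented. The danger lies in losing the hydrocarbon between this step and the next through Cope rearrangement on warming, proton-induced transannular cyclisation and evaporation on concentration, and in slowing of the cyclase by the diphosphate it releases. The fallback sets out from 3 and joins cyclase and oxidase in one vessel: cyclase, MgCl2, microsomes with CYP71AV8 and reductase, and the NADPH-regenerating system of step 4, in one aqueous phase without overlay at 30 °C. Germacrene A 4 is then oxidised as fast as it forms, through 5 and 6, and the route is rejoined at acid 7. The same ring bond is formed by the same enzyme, and no compound outside the list is made (F0).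

Step 6. The risk is low turnover of a membrane-bound P450 outside the cell, hydroxylation at carbons other than C6, and loss of the labile germacradiene acids over two successive cell-free incubations and extractions. The fallback sets out from acid 7 and uses whole cells. Resting Saccharomyces cerevisiae cells that co-express CYP71BL1, CYP71DD6 and the reductase are fed with 7 in glucose-containing buffer at pH 6 to 7. The two hydroxylations then run in the native membrane with cellular cofactor supply, 8 and 9 are not isolated, and the route is rejoined at eupatolide 10. No compound outside the list is made (F0).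

Step 8. The risk is insufficient site selectivity between C14 and C15 (or the ring methylene groups), a second oxidation at C15 with isomerisation of the C4–C5 olefin, and incomplete conversion. Further oxidation at C14 to aldehyde 14 is no loss, since 14 is the product of step 9. The fallback sets out from 12 and separates the choice of site from the oxygen transfer.
- Photo-oxygenation (O2, tetraphenylporphyrin, visible light, CH2Cl2, 0 °C; Schenck ene reaction) is known for lactones of the costunolide type to take place at the C1–C10 olefin with hydrogen loss from C14. It should give 1β-hydroperoxy-8β-methacryloyloxygermacra-4E,10(14),11(13)-trien-12,6α-olide F1, with attack expected from the outer face of the ring.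
- Reduction with PPh3 in CH2Cl2 at 0 °C should give the 1β-hydroxy-10(14)-ene lactone F2.
- A 1,3-transposition of this secondary allylic alcohol, catalysed by Ph3SiOReO3 in Et2O at low temperature, should move the oxygen to C14. It is driven by formation of the trisubstituted olefin and passes through a chair [3,3] shift with C2 equatorial, so C14 should end trans to C2, the same ring-cis geometry. The route is rejoined at 13.

Further compounds
F0 | step 3 | none | none
F0 | step 6 | none | none
F1 | step 8 | 1β-hydroperoxy-8β-methacryloyloxygermacra-4E,10(14),11(13)-trien-12,6α-olide | C=C(C)C(=O)O[C@@H]1CC(=C)[C@H](OO)CC/C(C)=C/[C@H]2OC(=O)C(=C)[C@@H]21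
F2 | step 8 | 1β-hydroxy-8β-methacryloyloxygermacra-4E,10(14),11(13)-trien-12,6α-olide | C=C(C)C(=O)O[C@@H]1CC(=C)[C@H](O)CC/C(C)=C/[C@H]2OC(=O)C(=C)[C@@H]21
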